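**Retrosynthetic overview**
- The last C–C bond is a base-free Stille coupling at the C(Me)–CH bond of the hydroxy-ketone diene: an iodo-lactone (fragments A+B) plus an (E)-vinylstannane (fragment C, TBS ether); desilylation ends the route.
- The left (E,E)-diene comes from a Suzuki coupling of an (E)-alkenylboronate (fragment A, tail) with the (E)-iodoalkene of the central unit (fragment B).
- The α-alkenyl iodide of fragment B comes from hydrozirconation–iodination of a methyl alkyne; the alkyne comes from an aldehyde, which comes from a PMB-oxymethyl arm put on a γ-lactone enolate anti to the ring methyl.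
- Ring order: the only ring (γ-lactone) is made first by oxidative lactonization (step 15), opened to a bis-silylated 1,4-diol while the arm is elaborated, and closed again by oxidative lactonization (step 26).
- Stereocentres: two Brown crotylborations (anti for B; syn plus Wacker oxidation for C), substrate-controlled lactone alkylation, chiral-pool bromohydrin for A.

Assumption: compounds 1, 3, 8, 9, 18, 22 and both antipodes of Ipc2BOMe are bought; PMBOCH2Cl is made fresh. (TBS = tert-butyldimethylsilyl, PMB = 4-methoxybenzyl, Ipc = isopinocampheyl, Bpin = pinacolatoboryl.)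

**Fragment A**

Step 1
Reactants: 1 (S)-3-bromo-2-methylpropan-1-ol
Product: 2 (S)-[(3-bromo-2-methylpropyl)oxy](tert-butyl)dimethylsilane
Conditions: TBSCl, imidazole, DMF, 0 °C → rt
Reagents that add atoms: tert-butyldimethylsilyl chloride, CC(C)(C)[Si](C)(C)Cl
Why: Standard silylation protects the primary alcohol for the organometallic coupling and leaves the stereocentre untouched.

Step 2
Reactants: 2 (S)-[(3-bromo-2-methylpropyl)oxy](tert-butyl)dimethylsilane; 3 propylmagnesium bromide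
Product: 4 (R)-tert-butyldimethyl[(2-methylhexyl)oxy]silane
Conditions: Li2CuCl4 (3 mol%), THF/NMP, −20 °C → rt
Reagents that add atoms: none
Why: Kochi-type copper-catalysed Grignard cross-coupling displaces the primary bromide away from the stereocentre, which is retained and only changes descriptor from S to R.

Step 3
Reactants: 4 (R)-tert-butyldimethyl[(2-methylhexyl)oxy]silane
Product: 5 (R)-2-methylhexan-1-ol
Conditions: camphorsulfonic acid (10 mol%), MeOH, rt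
Reagents that add atoms: none
Why: Acid-catalysed methanolysis cleaves the primary silyl ether without touching the stereocentre.

Step 4
Reactants: 5 (R)-2-methylhexan-1-ol
Product: 6 (R)-2-methylhexanal
Conditions: TEMPO (10 mol%), PhI(OAc)2, CH2Cl2, rt; used crude
Reagents that add atoms: none
Why: Oxoammonium (TEMPO/PhI(OAc)2) oxidation stops at the aldehyde under near-neutral conditions, so the α-stereocentre does not epimerise.

Step 5
Reactants: 6 (R)-2-methylhexanal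
Product: 7 4,4,5,5-tetramethyl-2-[(1E,3R)-3-methylhept-1-en-1-yl]-1,3,2-dioxaborolane
Conditions: Cl2CHBpin, CrCl2, LiI, THF, rt
Reagents that add atoms: 2-(dichloromethyl)-4,4,5,5-tetramethyl-1,3,2-dioxaborolane, ClC(Cl)B1OC(C)(C)C(C)(C)O1
Why: Takai–Utimoto olefination with the gem-dichromium boryl species gives the (E)-alkenylboronate under non-basic conditions that spare the α-stereocentre.

**Fragment C**

Step 6
Reactants: 8 (Z)-but-2-ene; 9 3-(trimethylsilyl)prop-2-ynal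
Product: 13 (3R,4S)-4-methyl-1-(trimethylsilyl)hex-5-en-1-yn-3-ol, via (Z)-crotylpotassium 10 (not isolated), via (Z)-crotyl-B(Ipc)2 11 (not isolated), via borinate ester 12 (not isolated)
Conditions: KOt-Bu, n-BuLi, THF, −78 → −45 °C; (+)-Ipc2BOMe, −78 °C; BF3·OEt2; 9, −78 °C; HOCH2CH2NH2, rt
Reagents that add atoms: none
Why: Brown asymmetric crotylboration: the (Z)-crotylborane reacts through a closed chair (Zimmerman–Traxler) transition state to give the syn pair, and the Ipc groups from (−)-α-pinene choose the aldehyde face, setting C3 (R) and C4 (S).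

Step 7
Reactants: 13 (3R,4S)-4-methyl-1-(trimethylsilyl)hex-5-en-1-yn-3-ol
Product: 14 tert-butyldimethyl{[(3R,4S)-4-methyl-1-(trimethylsilyl)hex-5-en-1-yn-3-yl]oxy}silane
Conditions: TBSOTf, 2,6-lutidine, CH2Cl2, −78 → 0 °C
Reagents that add atoms: tert-butyldimethylsilyl trifluoromethanesulfonate, CC(C)(C)[Si](C)(C)OS(=O)(=O)C(F)(F)F
Why: Silyl triflate with a hindered base silylates the secondary propargylic alcohol cleanly.

Step 8
Reactants: 14 tert-butyldimethyl{[(3R,4S)-4-methyl-1-(trimethylsilyl)hex-5-en-1-yn-3-yl]oxy}silane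
Product: 15 (3R,4R)-4-[(tert-butyldimethylsilyl)oxy]-3-methyl-6-(trimethylsilyl)hex-5-yn-2-one
Conditions: PdCl2 (10 mol%), CuCl, O2 (1 atm), DMF/H2O (7:1), rt
Reagents that add atoms: water, O
Why: Tsuji–Wacker oxidation (Markovnikov hydroxypalladation of the terminal alkene) gives the syn-aldol-type methyl ketone under neutral conditions that keep the α-methyl centre, while the silyl-capped alkyne is left alone.

Step 9
Reactants: 15 (3R,4R)-4-[(tert-butyldimethylsilyl)oxy]-3-methyl-6-(trimethylsilyl)hex-5-yn-2-one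
Product: 16 (3R,4R)-4-[(tert-butyldimethylsilyl)oxy]-3-methylhex-5-yn-2-one
Conditions: AgNO3 (10 mol%), acetone/H2O, rt
Reagents that add atoms: none
Why: Silver-catalysed protodesilylation frees the terminal alkyne under neutral conditions, avoiding base that would epimerise or β-eliminate the β-silyloxy ketone.

Step 10
Reactants: 16 (3R,4R)-4-[(tert-butyldimethylsilyl)oxy]-3-methylhex-5-yn-2-one
Product: 17 (3R,4R,5E)-4-[(tert-butyldimethylsilyl)oxy]-3-methyl-6-(tributylstannyl)hex-5-en-2-one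
Conditions: Bu3SnH, PdCl2(PPh3)2 (2 mol%), THF, 0 °C
Reagents that add atoms: tributyltin hydride, CCCC[SnH](CCCC)CCCC
Why: Palladium-catalysed syn-hydrostannation puts tin on the unhindered terminal carbon and gives the (E)-vinylstannane, with ketone and silyl ether untouched.

**Fragment B and assembly**

Step 11
Reactants: 18 prop-2-yn-1-ol
Product: 20 (2E)-3-iodo-2-methylprop-2-en-1-ol, via alkenylalane 19 (not isolated)
Conditions: Me3Al (3 equiv), Cp2ZrCl2 (0.25 equiv), CH2Cl2, 0 °C → rt; I2, THF, −30 → 0 °C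
Reagents that add atoms: trimethylaluminium, C[Al](C)C; iodine, I-I
Why: Negishi zirconium-catalysed carboalumination adds Me and Al syn with Al at the terminal carbon, and iodinolysis with retention gives only the (E)-iodide.

Step 12
Reactants: 20 (2E)-3-iodo-2-methylprop-2-en-1-ol
Product: 21 (2E)-3-iodo-2-methylprop-2-enal
Conditions: MnO2 (excess), CH2Cl2, rt; solution used directly
Reagents that add atoms: none
Why: MnO2 oxidises the allylic alcohol selectively to the volatile enal.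

Step 13
Reactants: 21 (2E)-3-iodo-2-methylprop-2-enal; 22 (E)-but-2-ene
Product: 26 (1E,3S,4S)-1-iodo-2,4-dimethylhexa-1,5-dien-3-ol, via (E)-crotylpotassium 23 (not isolated), via (E)-crotyl-B(Ipc)2 24 (not isolated), via borinate ester 25 (not isolated)
Conditions: KOt-Bu, n-BuLi, THF, −78 → −45 °C; (−)-Ipc2BOMe, −78 °C; BF3·OEt2; 21, −78 °C; HOCH2CH2NH2, rt
Reagents that add atoms: none
Why: Brown asymmetric crotylboration: the (E)-crotylborane gives the anti pair through the chair transition state and the Ipc groups from (+)-α-pinene select the aldehyde face, setting C3 (S) and C4 (S).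

Step 14
Reactants: 26 (1E,3S,4S)-1-iodo-2,4-dimethylhexa-1,5-dien-3-ol
Product: 28 (3S,4S,5E)-6-iodo-3,5-dimethylhex-5-ene-1,4-diol, via trialkylborane 27 (not isolated)
Conditions: 9-BBN-H (2.5 equiv), THF, 0 °C → rt; NaOH, H2O2, 0 °C
Reagents that add atoms: hydrogen peroxide, OO
Why: Anti-Markovnikov hydroboration–oxidation with bulky 9-BBN-H attacks only the monosubstituted alkene and leaves the trisubstituted iodoalkene alone.

Step 15
Reactants: 28 (3S,4S,5E)-6-iodo-3,5-dimethylhex-5-ene-1,4-diol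
Product: 30 (4S,5S)-5-[(1E)-1-iodoprop-1-en-2-yl]-4-methyloxolan-2-one, via lactol 29 (not isolated)
Conditions: TEMPO (20 mol%), PhI(OAc)2 (2.5 equiv), CH2Cl2, rt
Reagents that add atoms: none
Why: TEMPO/PhI(OAc)2 oxidative lactonization oxidises the primary alcohol selectively, the aldehyde closes to the lactol with the C4 hydroxyl and is oxidised on to the γ-lactone, the anti diol giving the 4,5-trans ring.

Step 16
Reactants: 30 (4S,5S)-5-[(1E)-1-iodoprop-1-en-2-yl]-4-methyloxolan-2-one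
Product: 32 (3R,4S,5S)-5-[(1E)-1-iodoprop-1-en-2-yl]-3-{[(4-methoxyphenyl)methoxy]methyl}-4-methyloxolan-2-one, via lithium enolate 31 (not isolated)
Conditions: LiN(i-Pr)2, THF, −78 °C; PMBOCH2Cl, −78 → −40 °C
Reagents that add atoms: 4-methoxybenzyl chloromethyl ether, COc1ccc(COCCl)cc1
Why: Lactone enolate alkylation (SN2 on the chloromethyl ether) occurs on the face anti to the adjacent C4 methyl, setting C3 with the new carbon arm trans to that methyl.

Step 17
Reactants: 32 (3R,4S,5S)-5-[(1E)-1-iodoprop-1-en-2-yl]-3-{[(4-methoxyphenyl)methoxy]methyl}-4-methyloxolan-2-one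
Product: 33 (2S,3S,4S,5E)-6-iodo-2-{[(4-methoxyphenyl)methoxy]methyl}-3,5-dimethylhex-5-ene-1,4-diol
Conditions: LiBH4, THF, 0 °C → rt
Reagents that add atoms: none
Why: Hydride reduction opens the lactone to the 1,4-diol (an α-formyl lactone would be an enolised 1,3-dicarbonyl), sparing vinyl iodide and PMB ether, and the two differently capped CH2O arms keep C2 stereodefined.

Step 18
Reactants: 33 (2S,3S,4S,5E)-6-iodo-2-{[(4-methoxyphenyl)methoxy]methyl}-3,5-dimethylhex-5-ene-1,4-diol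
Product: 34 (1E,3S,4S,5R)-3,6-bis[(tert-butyldimethylsilyl)oxy]-1-iodo-5-{[(4-methoxyphenyl)methoxy]methyl}-2,4-dimethylhex-1-ene
Conditions: TBSOTf (2.5 equiv), 2,6-lutidine, CH2Cl2, −78 → 0 °C
Reagents that add atoms: tert-butyldimethylsilyl trifluoromethanesulfonate, CC(C)(C)[Si](C)(C)OS(=O)(=O)C(F)(F)F
Why: Silyl triflate caps both the primary and the hindered secondary allylic hydroxyl.

Step 19
Reactants: 34 (1E,3S,4S,5R)-3,6-bis[(tert-butyldimethylsilyl)oxy]-1-iodo-5-{[(4-methoxyphenyl)methoxy]methyl}-2,4-dimethylhex-1-ene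
Product: 35 (2R,3S,4S,5E)-4-[(tert-butyldimethylsilyl)oxy]-2-{[(tert-butyldimethylsilyl)oxy]methyl}-6-iodo-3,5-dimethylhex-5-en-1-ol
Conditions: DDQ, CH2Cl2/pH 7 buffer, 0 °C
Reagents that add atoms: none
Why: DDQ removes the PMB ether by benzylic hydride abstraction and hydrolysis, leaving silyl ethers and the vinyl iodide intact.

Step 20
Reactants: 35 (2R,3S,4S,5E)-4-[(tert-butyldimethylsilyl)oxy]-2-{[(tert-butyldimethylsilyl)oxy]methyl}-6-iodo-3,5-dimethylhex-5-en-1-ol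
Product: 36 (2S,3S,4S,5E)-4-[(tert-butyldimethylsilyl)oxy]-2-{[(tert-butyldimethylsilyl)oxy]methyl}-6-iodo-3,5-dimethylhex-5-enal
Conditions: Dess–Martin periodinane, NaHCO3, CH2Cl2, 0 °C → rt
Reagents that add atoms: none
Why: Buffered Dess–Martin oxidation gives the α-branched β-silyloxy aldehyde without epimerisation.

Step 21
Reactants: 36 (2S,3S,4S,5E)-4-[(tert-butyldimethylsilyl)oxy]-2-{[(tert-butyldimethylsilyl)oxy]methyl}-6-iodo-3,5-dimethylhex-5-enal
Product: 37 (1E,3S,4S,5R)-3-[(tert-butyldimethylsilyl)oxy]-5-{[(tert-butyldimethylsilyl)oxy]methyl}-1-iodo-2,4-dimethylhept-1-en-6-yne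
Conditions: dimethyl (1-diazo-2-oxopropyl)phosphonate, K2CO3, MeOH, 0 °C → rt
Reagents that add atoms: dimethyl (1-diazo-2-oxopropyl)phosphonate, CC(=O)C(=[N+]=[N-])P(=O)(OC)OC
Why: Seyferth–Gilbert homologation in the Ohira–Bestmann version converts the aldehyde into the terminal alkyne under mild base that spares α-stereocentres of this β-silyloxy type.

Step 22
Reactants: 37 (1E,3S,4S,5R)-3-[(tert-butyldimethylsilyl)oxy]-5-{[(tert-butyldimethylsilyl)oxy]methyl}-1-iodo-2,4-dimethylhept-1-en-6-yne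
Product: 39 (1E,3S,4S,5R)-3-[(tert-butyldimethylsilyl)oxy]-5-{[(tert-butyldimethylsilyl)oxy]methyl}-1-iodo-2,4-dimethyloct-1-en-6-yne, via lithium acetylide 38 (not isolated)
Conditions: LiN(SiMe3)2, THF, −78 °C; MeI, −78 °C → rt
Reagents that add atoms: iodomethane, IC
Why: A non-nucleophilic amide base deprotonates only the terminal alkyne (the vinyl iodide is left alone) and the acetylide is methylated by SN2.

Step 23
Reactants: 39 (1E,3S,4S,5R)-3-[(tert-butyldimethylsilyl)oxy]-5-{[(tert-butyldimethylsilyl)oxy]methyl}-1-iodo-2,4-dimethyloct-1-en-6-yne; 7 4,4,5,5-tetramethyl-2-[(1E,3R)-3-methylhept-1-en-1-yl]-1,3,2-dioxaborolane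
Product: 40 (4R,5S,6S,7E,9E,11R)-6-[(tert-butyldimethylsilyl)oxy]-4-{[(tert-butyldimethylsilyl)oxy]methyl}-5,7,11-trimethylpentadeca-7,9-dien-2-yne
Conditions: Pd(PPh3)4 (5 mol%), aq. NaOH (2 M), THF, rt → 45 °C
Reagents that add atoms: none
Why: Suzuki–Miyaura coupling of the (E)-iodoalkene with the (E)-alkenylboronate proceeds with retention at both partners to give the (E,E)-diene, the internal alkyne being inert.

Step 24
Reactants: 40 (4R,5S,6S,7E,9E,11R)-6-[(tert-butyldimethylsilyl)oxy]-4-{[(tert-butyldimethylsilyl)oxy]methyl}-5,7,11-trimethylpentadeca-7,9-dien-2-yne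
Product: 42 (2E,4R,5S,6S,7E,9E,11R)-6-[(tert-butyldimethylsilyl)oxy]-4-{[(tert-butyldimethylsilyl)oxy]methyl}-2-iodo-5,7,11-trimethylpentadeca-2,7,9-triene, via alkenylzirconocene 41 (not isolated)
Conditions: Cp2Zr(H)Cl (2 equiv), THF, rt → 45 °C; I2, THF, −20 °C, dark
Reagents that add atoms: iodine, I-I
Why: Hydrozirconation adds Zr–H syn with zirconium on the less hindered methyl-bearing alkyne carbon (the alkyne reacts faster than the internal diene), and iodinolysis with retention gives the (E)-2-iodoalkene.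

Step 25
Reactants: 42 (2E,4R,5S,6S,7E,9E,11R)-6-[(tert-butyldimethylsilyl)oxy]-4-{[(tert-butyldimethylsilyl)oxy]methyl}-2-iodo-5,7,11-trimethylpentadeca-2,7,9-triene
Product: 43 (2R,3S,4S,5E,7E,9R)-2-[(1E)-2-iodoprop-1-en-1-yl]-3,5,9-trimethyltrideca-5,7-diene-1,4-diol
Conditions: HF·pyridine, pyridine, THF, 0 °C → rt
Reagents that add atoms: none
Why: Buffered fluoride removes both silyl ethers and returns the 1,4-diol without ionising the dienylic alcohol.

Step 26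
Reactants: 43 (2R,3S,4S,5E,7E,9R)-2-[(1E)-2-iodoprop-1-en-1-yl]-3,5,9-trimethyltrideca-5,7-diene-1,4-diol
Product: 45 (3R,4S,5S)-3-[(1E)-2-iodoprop-1-en-1-yl]-4-methyl-5-[(2E,4E,6R)-6-methyldeca-2,4-dien-2-yl]oxolan-2-one, via lactol 44 (not isolated)
Conditions: TEMPO (20 mol%), PhI(OAc)2 (2.5 equiv), CH2Cl2, rt
Reagents that add atoms: none
Why: A second oxidative lactonization closes the ring through the lactol, and the C3 configuration fixed in step 16 now places all three ring substituents mutually trans.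

Step 27
Reactants: 45 (3R,4S,5S)-3-[(1E)-2-iodoprop-1-en-1-yl]-4-methyl-5-[(2E,4E,6R)-6-methyldeca-2,4-dien-2-yl]oxolan-2-one; 17 (3R,4R,5E)-4-[(tert-butyldimethylsilyl)oxy]-3-methyl-6-(tributylstannyl)hex-5-en-2-one
Product: 46 (3S,4S,5S)-3-[(1E,3E,5S,6R)-5-[(tert-butyldimethylsilyl)oxy]-2,6-dimethyl-7-oxoocta-1,3-dien-1-yl]-4-methyl-5-[(2E,4E,6R)-6-methyldeca-2,4-dien-2-yl]oxolan-2-one
Conditions: Pd(PPh3)4 (5 mol%), Cu(O2CC4H3S) [copper thiophene-2-carboxylate, CuTC] (1.5 equiv), NMP, 0 °C → rt, dark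
Reagents that add atoms: none
Why: Stille coupling promoted by copper thiophene-2-carboxylate joins the two halves under base-free conditions with retention of both alkene geometries, so the epimerisable C3–H and the β-silyloxy ketone survive.

Step 28
Reactants: 46 (3S,4S,5S)-3-[(1E,3E,5S,6R)-5-[(tert-butyldimethylsilyl)oxy]-2,6-dimethyl-7-oxoocta-1,3-dien-1-yl]-4-methyl-5-[(2E,4E,6R)-6-methyldeca-2,4-dien-2-yl]oxolan-2-one
Product: 47 (3S,4S,5S)-3-[(1E,3E,5S,6R)-5-hydroxy-2,6-dimethyl-7-oxoocta-1,3-dien-1-yl]-4-methyl-5-[(2E,4E,6R)-6-methyldeca-2,4-dien-2-yl]oxolan-2-one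
Conditions: HF·pyridine, pyridine, THF, 0 °C → rt
Reagents that add atoms: none
Why: Buffered fluoride cleaves the last silyl ether without acid or base strong enough to dehydrate or epimerise the β-hydroxy ketone.

**Compound list**

1 | (S)-3-bromo-2-methylpropan-1-ol | C[C@H](CBr)CO | starting material
2 | (S)-[(3-bromo-2-methylpropyl)oxy](tert-butyl)dimethylsilane | C[C@H](CBr)CO[Si](C)(C)C(C)(C)C | intermediate
3 | propylmagnesium bromide | CCC[Mg]Br | starting material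
4 | (R)-tert-butyldimethyl[(2-methylhexyl)oxy]silane | C[C@H](CCCC)CO[Si](C)(C)C(C)(C)C | intermediate
5 | (R)-2-methylhexan-1-ol | C[C@H](CCCC)CO | intermediate
6 | (R)-2-methylhexanal | C[C@H](CCCC)C=O | intermediate
7 | 4,4,5,5-tetramethyl-2-[(1E,3R)-3-methylhept-1-en-1-yl]-1,3,2-dioxaborolane (fragment A) | C[C@H](CCCC)/C=C/B1OC(C)(C)C(C)(C)O1 | intermediate
8 | (Z)-but-2-ene | C/C=C\C | starting material
9 | 3-(trimethylsilyl)prop-2-ynal | C[Si](C)(C)C#CC=O | starting material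
10 | (Z)-but-2-en-1-ylpotassium | C/C=C\[CH2-].[K+] | intermediate
11 | [(2Z)-but-2-en-1-yl]diisopinocampheylborane (Ipc from (−)-α-pinene) | C/C=C\CB([C@H]1C[C@H]2C[C@@H]([C@@H]1C)C2(C)C)[C@H]1C[C@H]2C[C@@H]([C@@H]1C)C2(C)C | intermediate
12 | diisopinocampheylborinate ester of 13 | C[Si](C)(C)C#C[C@H](OB([C@H]1C[C@H]2C[C@@H]([C@@H]1C)C2(C)C)[C@H]1C[C@H]2C[C@@H]([C@@H]1C)C2(C)C)[C@@H](C)C=C | intermediate
13 | (3R,4S)-4-methyl-1-(trimethylsilyl)hex-5-en-1-yn-3-ol | C[Si](C)(C)C#C[C@H](O)[C@@H](C)C=C | intermediate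
14 | tert-butyldimethyl{[(3R,4S)-4-methyl-1-(trimethylsilyl)hex-5-en-1-yn-3-yl]oxy}silane | C[Si](C)(C)C#C[C@H](O[Si](C)(C)C(C)(C)C)[C@@H](C)C=C | intermediate
15 | (3R,4R)-4-[(tert-butyldimethylsilyl)oxy]-3-methyl-6-(trimethylsilyl)hex-5-yn-2-one | C[Si](C)(C)C#C[C@H](O[Si](C)(C)C(C)(C)C)[C@@H](C)C(C)=O | intermediate
16 | (3R,4R)-4-[(tert-butyldimethylsilyl)oxy]-3-methylhex-5-yn-2-one | C#C[C@H](O[Si](C)(C)C(C)(C)C)[C@@H](C)C(C)=O | intermediate
17 | (3R,4R,5E)-4-[(tert-butyldimethylsilyl)oxy]-3-methyl-6-(tributylstannyl)hex-5-en-2-one (fragment C) | CCCC[Sn](CCCC)(CCCC)/C=C/[C@H](O[Si](C)(C)C(C)(C)C)[C@@H](C)C(C)=O | intermediate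
18 | prop-2-yn-1-ol | C#CCO | starting material
19 | dimethyl[(1E)-3-(dimethylalumanyloxy)-2-methylprop-1-en-1-yl]alumane | C[Al](C)/C=C(\C)CO[Al](C)C | intermediate
20 | (2E)-3-iodo-2-methylprop-2-en-1-ol | I/C=C(\C)CO | intermediate
21 | (2E)-3-iodo-2-methylprop-2-enal | I/C=C(\C)C=O | intermediate
22 | (E)-but-2-ene | C/C=C/C | starting material
23 | (E)-but-2-en-1-ylpotassium | C/C=C/[CH2-].[K+] | intermediate
24 | [(2E)-but-2-en-1-yl]diisopinocampheylborane (Ipc from (+)-α-pinene) | C/C=C/CB([C@@H]1C[C@@H]2C[C@H]([C@H]1C)C2(C)C)[C@@H]1C[C@@H]2C[C@H]([C@H]1C)C2(C)C | intermediate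
25 | diisopinocampheylborinate ester of 26 | I/C=C(\C)[C@@H](OB([C@@H]1C[C@@H]2C[C@H]([C@H]1C)C2(C)C)[C@@H]1C[C@@H]2C[C@H]([C@H]1C)C2(C)C)[C@@H](C)C=C | intermediate
26 | (1E,3S,4S)-1-iodo-2,4-dimethylhexa-1,5-dien-3-ol | I/C=C(\C)[C@@H](O)[C@@H](C)C=C | intermediate
27 | B-alkyl-9-BBN adduct of 26 (O-borinate at C3) | I/C=C(\C)[C@@H](OB1C2CCCC1CCC2)[C@@H](C)CCB1C2CCCC1CCC2 | intermediate
28 | (3S,4S,5E)-6-iodo-3,5-dimethylhex-5-ene-1,4-diol | I/C=C(\C)[C@@H](O)[C@@H](C)CCO | intermediate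
29 | (4S,5S)-5-[(1E)-1-iodoprop-1-en-2-yl]-4-methyloxolan-2-ol (anomer mixture) | I/C=C(\C)[C@H]1OC(O)C[C@@H]1C | intermediate
30 | (4S,5S)-5-[(1E)-1-iodoprop-1-en-2-yl]-4-methyloxolan-2-one | I/C=C(\C)[C@H]1OC(=O)C[C@@H]1C | intermediate
31 | lithium enolate of 30 | I/C=C(\C)[C@H]1OC([O-])=C[C@@H]1C.[Li+] | intermediate
32 | (3R,4S,5S)-5-[(1E)-1-iodoprop-1-en-2-yl]-3-{[(4-methoxyphenyl)methoxy]methyl}-4-methyloxolan-2-one | I/C=C(\C)[C@H]1OC(=O)[C@@H](COCc2ccc(OC)cc2)[C@@H]1C | intermediate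
33 | (2S,3S,4S,5E)-6-iodo-2-{[(4-methoxyphenyl)methoxy]methyl}-3,5-dimethylhex-5-ene-1,4-diol | I/C=C(\C)[C@@H](O)[C@@H](C)[C@@H](CO)COCc1ccc(OC)cc1 | intermediate
34 | (1E,3S,4S,5R)-3,6-bis[(tert-butyldimethylsilyl)oxy]-1-iodo-5-{[(4-methoxyphenyl)methoxy]methyl}-2,4-dimethylhex-1-ene | I/C=C(\C)[C@@H](O[Si](C)(C)C(C)(C)C)[C@@H](C)[C@@H](CO[Si](C)(C)C(C)(C)C)COCc1ccc(OC)cc1 | intermediate
35 | (2R,3S,4S,5E)-4-[(tert-butyldimethylsilyl)oxy]-2-{[(tert-butyldimethylsilyl)oxy]methyl}-6-iodo-3,5-dimethylhex-5-en-1-ol | I/C=C(\C)[C@@H](O[Si](C)(C)C(C)(C)C)[C@@H](C)[C@@H](CO[Si](C)(C)C(C)(C)C)CO | intermediate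
36 | (2S,3S,4S,5E)-4-[(tert-butyldimethylsilyl)oxy]-2-{[(tert-butyldimethylsilyl)oxy]methyl}-6-iodo-3,5-dimethylhex-5-enal | I/C=C(\C)[C@@H](O[Si](C)(C)C(C)(C)C)[C@@H](C)[C@@H](CO[Si](C)(C)C(C)(C)C)C=O | intermediate
37 | (1E,3S,4S,5R)-3-[(tert-butyldimethylsilyl)oxy]-5-{[(tert-butyldimethylsilyl)oxy]methyl}-1-iodo-2,4-dimethylhept-1-en-6-yne | I/C=C(\C)[C@@H](O[Si](C)(C)C(C)(C)C)[C@@H](C)[C@@H](CO[Si](C)(C)C(C)(C)C)C#C | intermediate
38 | lithium acetylide of 37 | I/C=C(\C)[C@@H](O[Si](C)(C)C(C)(C)C)[C@@H](C)[C@@H](CO[Si](C)(C)C(C)(C)C)C#[C-].[Li+] | intermediate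
39 | (1E,3S,4S,5R)-3-[(tert-butyldimethylsilyl)oxy]-5-{[(tert-butyldimethylsilyl)oxy]methyl}-1-iodo-2,4-dimethyloct-1-en-6-yne | I/C=C(\C)[C@@H](O[Si](C)(C)C(C)(C)C)[C@@H](C)[C@@H](CO[Si](C)(C)C(C)(C)C)C#CC | intermediate
40 | (4R,5S,6S,7E,9E,11R)-6-[(tert-butyldimethylsilyl)oxy]-4-{[(tert-butyldimethylsilyl)oxy]methyl}-5,7,11-trimethylpentadeca-7,9-dien-2-yne | CCCC[C@@H](C)/C=C/C=C(\C)[C@@H](O[Si](C)(C)C(C)(C)C)[C@@H](C)[C@@H](CO[Si](C)(C)C(C)(C)C)C#CC | intermediate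
41 | alkenylzirconocene chloride from 40 (Zr at C2) | CCCC[C@@H](C)/C=C/C=C(\C)[C@@H](O[Si](C)(C)C(C)(C)C)[C@@H](C)[C@@H](CO[Si](C)(C)C(C)(C)C)/C=C(\C)[Zr](Cl)(C1C=CC=C1)C1C=CC=C1 | intermediate
42 | (2E,4R,5S,6S,7E,9E,11R)-6-[(tert-butyldimethylsilyl)oxy]-4-{[(tert-butyldimethylsilyl)oxy]methyl}-2-iodo-5,7,11-trimethylpentadeca-2,7,9-triene | CCCC[C@@H](C)/C=C/C=C(\C)[C@@H](O[Si](C)(C)C(C)(C)C)[C@@H](C)[C@@H](CO[Si](C)(C)C(C)(C)C)/C=C(\C)I | intermediate
43 | (2R,3S,4S,5E,7E,9R)-2-[(1E)-2-iodoprop-1-en-1-yl]-3,5,9-trimethyltrideca-5,7-diene-1,4-diol | CCCC[C@@H](C)/C=C/C=C(\C)[C@@H](O)[C@@H](C)[C@@H](CO)/C=C(\C)I | intermediate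
44 | (3R,4S,5S)-3-[(1E)-2-iodoprop-1-en-1-yl]-4-methyl-5-[(2E,4E,6R)-6-methyldeca-2,4-dien-2-yl]oxolan-2-ol (anomer mixture) | CCCC[C@@H](C)/C=C/C=C(\C)[C@H]1OC(O)[C@@H](/C=C(\C)I)[C@@H]1C | intermediate
45 | (3R,4S,5S)-3-[(1E)-2-iodoprop-1-en-1-yl]-4-methyl-5-[(2E,4E,6R)-6-methyldeca-2,4-dien-2-yl]oxolan-2-one (fragments A+B) | CCCC[C@@H](C)/C=C/C=C(\C)[C@H]1OC(=O)[C@@H](/C=C(\C)I)[C@@H]1C | intermediate
46 | (3S,4S,5S)-3-[(1E,3E,5S,6R)-5-[(tert-butyldimethylsilyl)oxy]-2,6-dimethyl-7-oxoocta-1,3-dien-1-yl]-4-methyl-5-[(2E,4E,6R)-6-methyldeca-2,4-dien-2-yl]oxolan-2-one | CCCC[C@@H](C)/C=C/C=C(\C)[C@H]1OC(=O)[C@@H](/C=C(C)/C=C/[C@H](O[Si](C)(C)C(C)(C)C)[C@@H](C)C(C)=O)[C@@H]1C | intermediate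
47 | (3S,4S,5S)-3-[(1E,3E,5S,6R)-5-hydroxy-2,6-dimethyl-7-oxoocta-1,3-dien-1-yl]-4-methyl-5-[(2E,4E,6R)-6-methyldeca-2,4-dien-2-yl]oxolan-2-one | CCCC[C@@H](C)/C=C/C=C(\C)[C@H]1OC(=O)[C@@H](/C=C(C)/C=C/[C@H](O)[C@@H](C)C(C)=O)[C@@H]1C | target

**Totals**

Total step count: 28. Longest linear sequence: 18 steps (steps 11–28, from prop-2-yn-1-ol 18).

**Three steps most likely to fail**

Step 24 (hydrozirconation–iodination of 40). The regiochemistry on the internal alkyne may be incomplete and the diene may be attacked by excess Cp2Zr(H)Cl or iodine. Fallback: setting out from 40, palladium-catalysed syn-hydrostannation (Bu3SnH, PdCl2(PPh3)2, THF, 0 °C) gives tributyl[(2E,4R,5S,6S,7E,9E,11R)-6-[(tert-butyldimethylsilyl)oxy]-4-{[(tert-butyldimethylsilyl)oxy]methyl}-5,7,11-trimethylpentadeca-2,7,9-trien-2-yl]stannane F1. Iododestannylation of this (I2, CH2Cl2, −20 °C) rejoins the route at 42.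

Step 27 (Stille coupling on 45). The iodide is hindered, and zerovalent palladium could ionise the dienylic C5–O bond of the lactone or erode C3. Fallback: join the halves before the ring exists. Setting out from 42, Stille coupling with 17 (Pd2(dba)3, AsPh3, CuI, DMF, rt) gives (3R,4S,5E,7E,9S,10S,11S,12E,14E,16R)-4,11-bis[(tert-butyldimethylsilyl)oxy]-9-{[(tert-butyldimethylsilyl)oxy]methyl}-3,7,10,12,16-pentamethylicosa-5,7,12,14-tetraen-2-one F2. HF·pyridine then removes the three silyl groups to give (3R,4S,5E,7E,9S,10S,11S,12E,14E,16R)-4,11-dihydroxy-9-(hydroxymethyl)-3,7,10,12,16-pentamethylicosa-5,7,12,14-tetraen-2-one F3. TEMPO/PhI(OAc)2 oxidises the primary alcohol chemoselectively and closes the lactone through the lactol, coming back to the route at 47.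

Step 8 (Wacker oxidation of 14). The alkynylsilane can bind divalent palladium and some aldehyde regioisomer may form. Fallback: make the ketone by an auxiliary aldol instead, setting out from 9. Evans syn-aldol of 9 with the dibutylboron enolate of (4R)-4-benzyl-3-propanoyl-1,3-oxazolidin-2-one (Bu2BOTf, i-Pr2NEt, CH2Cl2, −78 °C) gives (4R)-4-benzyl-3-[(2R,3R)-3-hydroxy-2-methyl-5-(trimethylsilyl)pent-4-ynoyl]-1,3-oxazolidin-2-one F4. Transamidation (MeONHMe·HCl, Me3Al) gives (2R,3R)-3-hydroxy-N-methoxy-N,2-dimethyl-5-(trimethylsilyl)pent-4-ynamide F5. Silylation (TBSOTf, 2,6-lutidine) gives (2R,3R)-3-[(tert-butyldimethylsilyl)oxy]-N-methoxy-N,2-dimethyl-5-(trimethylsilyl)pent-4-ynamide F6. MeMgBr (THF, 0 °C) then delivers 15, where the route resumes.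

**Further compounds**

F1 | step 24 | tributyl[(2E,4R,5S,6S,7E,9E,11R)-6-[(tert-butyldimethylsilyl)oxy]-4-{[(tert-butyldimethylsilyl)oxy]methyl}-5,7,11-trimethylpentadeca-2,7,9-trien-2-yl]stannane | CCCC[C@@H](C)/C=C/C=C(\C)[C@@H](O[Si](C)(C)C(C)(C)C)[C@@H](C)[C@@H](CO[Si](C)(C)C(C)(C)C)/C=C(\C)[Sn](CCCC)(CCCC)CCCC
F2 | step 27 | (3R,4S,5E,7E,9S,10S,11S,12E,14E,16R)-4,11-bis[(tert-butyldimethylsilyl)oxy]-9-{[(tert-butyldimethylsilyl)oxy]methyl}-3,7,10,12,16-pentamethylicosa-5,7,12,14-tetraen-2-one | CCCC[C@@H](C)/C=C/C=C(\C)[C@@H](O[Si](C)(C)C(C)(C)C)[C@@H](C)[C@@H](CO[Si](C)(C)C(C)(C)C)/C=C(C)/C=C/[C@H](O[Si](C)(C)C(C)(C)C)[C@@H](C)C(C)=O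
F3 | step 27 | (3R,4S,5E,7E,9S,10S,11S,12E,14E,16R)-4,11-dihydroxy-9-(hydroxymethyl)-3,7,10,12,16-pentamethylicosa-5,7,12,14-tetraen-2-one | CCCC[C@@H](C)/C=C/C=C(\C)[C@@H](O)[C@@H](C)[C@@H](CO)/C=C(C)/C=C/[C@H](O)[C@@H](C)C(C)=O
F4 | step 8 | (4R)-4-benzyl-3-[(2R,3R)-3-hydroxy-2-methyl-5-(trimethylsilyl)pent-4-ynoyl]-1,3-oxazolidin-2-one | C[Si](C)(C)C#C[C@H](O)[C@@H](C)C(=O)N1[C@H](Cc2ccccc2)COC1=O
F5 | step 8 | (2R,3R)-3-hydroxy-N-methoxy-N,2-dimethyl-5-(trimethylsilyl)pent-4-ynamide | C[Si](C)(C)C#C[C@H](O)[C@@H](C)C(=O)N(C)OC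
F6 | step 8 | (2R,3R)-3-[(tert-butyldimethylsilyl)oxy]-N-methoxy-N,2-dimethyl-5-(trimethylsilyl)pent-4-ynamide | C[Si](C)(C)C#C[C@H](O[Si](C)(C)C(C)(C)C)[C@@H](C)C(=O)N(C)OC
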